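Ring A is disconnected at C1–C2 and C3–C4, so that its unsubstituted C2–C3 ethano bridge comes from vinyltriphenylphosphonium bromide. The key step exploits the 1,5-relationship across C10–C5 between a non-enolisable C1 aldehyde on quaternary C10 and the C19 ester on C4: the ester enolate adds to the vinylphosphonium salt (C3–C4, quaternary C4 set) and the resulting ylide closes ring A by intramolecular Wittig olefination (C1=C2). The precursor is a monocyclic ring B aldehyde ester made from (R)-carvone, whose isopropenyl group supplies C4, C18 and C19. Ring B is then elaborated to the 7α-acetoxy-8(17)-ene and the 12E-diene side chain.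

Key step: step 8

Remark: the target is read as 7α-acetoxylabda-8(17),12E,14-trien-19-oic acid of the normal labdane series. Labdane numbering is used for all compounds, including the ring carbons of the monocyclic precursors: C18 = 4α-methyl, C19 = 4β-carboxyl carbon, C20 = 10β-methyl, C17 on C8.

Step 1
Reactants: 1 (R)-(−)-carvone
Product: 3 (5R,6S)-6-methylcarvone, via lithium dienolate 2 (not isolated)
Conditions: LiN(iPr)2 (LDA), THF, −78 °C; MeI, −78 → −20 °C
Reagents that add atoms: iodomethane, CI
Why: Kinetic α′-deprotonation of the enone gives the cross-conjugated lithium dienolate, whose C-methylation (enolate alkylation) occurs mainly anti to the isopropenyl group; the new centre (future C10) is planarised again in step 2, so both epimers are used.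

Step 2
Reactants: 3 (5R,6S)-6-methylcarvone
Product: 5 (5S,6R)-6-(hydroxymethyl)-6-methylcarvone, via lithium dienolate 4 (not isolated)
Conditions: LiN(iPr)2 (LDA), THF, −78 °C; CH2O (gas, from cracked paraformaldehyde), −78 °C; AcOH quench
Reagents that add atoms: formaldehyde, C=O
Why: Aldol addition of the regenerated tetrasubstituted lithium enolate to monomeric formaldehyde takes place on the face anti to the neighbouring isopropenyl group, which sets quaternary C10 with the methyl group (C20) cis and the hydroxymethyl carbon (C1) trans to the C5 substituent.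

Step 3
Reactants: 5 (5S,6R)-6-(hydroxymethyl)-6-methylcarvone
Product: 6 [(1S,6S)-1,3-dimethyl-2-methylidene-6-(prop-1-en-2-yl)cyclohex-3-en-1-yl]methanol
Conditions: Zn, CH2Br2, TiCl4, THF/CH2Cl2, 0 → 25 °C
Reagents that add atoms: dibromomethane, BrCBr
Why: Takai–Lombardo methylenation with the non-basic zinc/titanium methylene reagent converts the hindered C9 ketone into the exocyclic alkene (C11) without the retro-aldol cleavage that a basic ylide would provoke in this β-hydroxy ketone, and no stereocentre is affected.

Step 4
Reactants: 6 [(1S,6S)-1,3-dimethyl-2-methylidene-6-(prop-1-en-2-yl)cyclohex-3-en-1-yl]methanol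
Product: 8 2-[6-(hydroxymethyl)-4,6-dimethyl-5-methylidenecyclohex-3-en-1-yl]propan-1-ol, via bis-9-BBN adduct 7 (not isolated)
Conditions: 9-BBN (2.2 equiv), THF, 0 → 25 °C; NaOH, H2O2, 0 °C
Reagents that add atoms: hydrogen peroxide, OO
Why: Hydroboration–oxidation with the bulky 9-BBN is selective for the unhindered isolated 1,1-disubstituted isopropenyl alkene over the hindered conjugated C9=C11 and C7=C8 alkenes and places the hydroxyl on the terminal carbon (C19), the new C4 centre being formed as an inconsequential epimer mixture that is enolised in step 8.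

Step 5
Reactants: 8 2-[6-(hydroxymethyl)-4,6-dimethyl-5-methylidenecyclohex-3-en-1-yl]propan-1-ol
Product: 10 trans-fused δ-lactone C19(=O)–O–C1H2 between C4 and C10, via lactol 9 (not isolated)
Conditions: TEMPO (cat.), PhI(OAc)2, CH2Cl2, 25 °C
Reagents that add atoms: none
Why: TEMPO-catalysed oxidative lactonisation: the bulky oxoammonium oxidant attacks the less hindered C19 hydroxyl first, the hydroxy aldehyde closes to the lactol with the neopentyl C1 hydroxyl and is oxidised on to the δ-lactone, which differentiates the two primary alcohols without protecting groups.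

Step 6
Reactants: 10 trans-fused δ-lactone
Product: 12 methyl 2-[6-(hydroxymethyl)-4,6-dimethyl-5-methylidenecyclohex-3-en-1-yl]propanoate, via potassium carboxylate 11 (not isolated)
Conditions: KOH, THF/H2O, 25 °C; evaporate; MeI, DMF, 25 °C
Reagents that add atoms: potassium hydroxide, [K+].[OH-]; iodomethane, CI
Why: Saponification of the lactone followed by SN2 O-methylation of the potassium carboxylate under neutral conditions gives the open hydroxy ester while the neopentyl alcohol stays free; the crude product is oxidised at once to forestall relactonisation.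

Step 7
Reactants: 12 methyl 2-[6-(hydroxymethyl)-4,6-dimethyl-5-methylidenecyclohex-3-en-1-yl]propanoate
Product: 13 methyl 2-(6-formyl-4,6-dimethyl-5-methylidenecyclohex-3-en-1-yl)propanoate
Conditions: Dess–Martin periodinane, NaHCO3, CH2Cl2, 0 → 25 °C
Reagents that add atoms: none
Why: Dess–Martin oxidation converts the neopentyl alcohol into the non-enolisable C1 aldehyde under buffered neutral conditions that leave the ester, the diene and the (here irrelevant) epimerisable C4 centre untouched.

Step 8
Reactants: 13 methyl 2-(6-formyl-4,6-dimethyl-5-methylidenecyclohex-3-en-1-yl)propanoate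
Product: 16 methyl 12,13,14,15,16-pentanorlabda-1,7,9(11)-trien-19-oate, via lithium ester enolate 14 (not isolated), via phosphorus ylide 15 (not isolated)
Conditions: LiTMP (lithium 2,2,6,6-tetramethylpiperidide, 1.1 equiv), THF, −78 °C; CH2=CHPPh3Br (1.3 equiv), −78 → 25 °C
Reagents that add atoms: vinyltriphenylphosphonium bromide, C=C[P+](c1ccccc1)(c1ccccc1)c1ccccc1.[Br-]
Why: LiTMP, which has no transferable hydride and is too hindered to add to the neopentyl C1 aldehyde, removes the C4 proton, and the lithium ester enolate adds in Michael fashion to the vinylphosphonium salt, forming C3–C4 and a phosphorus ylide at C2. The ylide then condenses with the C1 aldehyde through an oxaphosphetane, forming C1=C2 and releasing Ph3PO; the closest known reaction type is the Michael addition–intramolecular Wittig annulation of carbonyl-bearing enolates with vinyltriphenylphosphonium salts. Ring A closes by attack of the C2 ylide carbon on the exocyclic C1 carbonyl (6-exo-trig addition, then cycloreversion of the oxaphosphetane), which can only give the cis ring alkene. The one new stereocentre, quaternary C4, is set in the Michael step under A(1,3) strain control: an oxygen substituent on C19 is always cis to C5, so the C5–H bond eclipses the enolate double bond and the electrophile approaches anti to the fully substituted C10, on the side of C6, which places C19 axial (β) once the ring has closed. Chemoselectivity requires the ylide to choose the aldehyde, which is secured because the only other carbonyl, the hindered ester, would give a four-membered ring. Both C4 epimers of 13 converge because C4 is planar in the enolate.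

Step 9
Reactants: 16 methyl 12,13,14,15,16-pentanorlabda-1,7,9(11)-trien-19-oate
Product: 18 methyl 14,15,16-trinorlabda-1,7,12-trien-19-oate, via B-alkyl-9-BBN 17 (not isolated)
Conditions: 9-BBN, THF, 60 °C; then PdCl2(dppf) (5 mol%), 3 M aq. NaOH, CH2=CHBr (1 M in THF), 25 → 50 °C
Reagents that add atoms: vinyl bromide, C=CBr
Why: Hydroboration followed by B-alkyl Suzuki–Miyaura coupling: 9-BBN adds only to the 1,1-disubstituted C9=C11 alkene (boron to C11), delivering hydrogen to C9 from the α face opposite the axial C10 methyl group so that H9 is α and the side chain equatorial, and the palladium-catalysed coupling with vinyl bromide then forms C11–C12.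

Step 10
Reactants: 18 methyl 14,15,16-trinorlabda-1,7,12-trien-19-oate
Product: 19 methyl 14-oxo-15-norlabda-1,7,12E-trien-19-oate
Conditions: methacrolein (10 equiv), second-generation Hoveyda–Grubbs catalyst (5 mol%), CH2Cl2, 40 °C
Reagents that add atoms: methacrolein, C=C(C)C=O
Why: Olefin cross-metathesis: only the monosubstituted terminal alkene engages the ruthenium carbene, the unstrained cis ring alkene and the trisubstituted alkene are inert, and the trisubstituted enal is formed as the thermodynamically favoured E isomer.

Step 11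
Reactants: 19 methyl 14-oxo-15-norlabda-1,7,12E-trien-19-oate
Product: 20 methyl 14-oxo-15-norlabda-7,12E-dien-19-oate
Conditions: KO2CN=NCO2K (excess), AcOH, pyridine, 25 °C
Reagents that add atoms: none
Why: Diimide reduction (concerted syn transfer of H2) is strongly biased towards the cis-disubstituted C1=C2 bond over the two trisubstituted alkenes and, being metal-free, spares the aldehyde.

Step 12
Reactants: 20 methyl 14-oxo-15-norlabda-7,12E-dien-19-oate
Product: 21 methyl 7α,8α-epoxy-14-oxo-15-norlabd-12E-en-19-oate
Conditions: mCPBA, NaHCO3, CH2Cl2, 0 °C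
Reagents that add atoms: 3-chloroperoxybenzoic acid, OOC(=O)c1cccc(Cl)c1
Why: Prilezhaev epoxidation occurs at the only electron-rich alkene (the enal alkene is deactivated) and from the α face, because the β face of C7=C8 is shielded by the axial C10 methyl group, which sets the C7–O bond α.

Step 13
Reactants: 21 methyl 7α,8α-epoxy-14-oxo-15-norlabd-12E-en-19-oate
Product: 22 methyl 7α,8α-epoxylabda-12E,14-dien-19-oate
Conditions: Ph3PCH3Br, KOtBu, THF, 0 °C; then 21, 0 → 25 °C
Reagents that add atoms: methyltriphenylphosphonium bromide, C[P+](c1ccccc1)(c1ccccc1)c1ccccc1.[Br-]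
Why: Wittig methylenation of the enal completes the 12E,14-diene with retention of the E geometry, and the epoxide and the hindered ester do not react with the ylide.

Step 14
Reactants: 22 methyl 7α,8α-epoxylabda-12E,14-dien-19-oate
Product: 23 methyl 7α-hydroxylabda-8(17),12E,14-trien-19-oate
Conditions: Al(OiPr)3 (promoter), toluene, 110 °C
Reagents that add atoms: none
Why: Aluminium isopropoxide promoted epoxide-to-allylic-alcohol isomerisation: aluminium binds the epoxide oxygen and a syn β-hydrogen is removed from the least substituted position (the C17 methyl) through a cyclic transition state with cleavage of C8–O, so the exocyclic 8(17)-alkene forms and the C7–O bond keeps its α configuration.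

Step 15
Reactants: 23 methyl 7α-hydroxylabda-8(17),12E,14-trien-19-oate
Product: 24 7α-hydroxylabda-8(17),12E,14-trien-19-oic acid
Conditions: NaSEt, DMF, 80 °C; then 1 M HCl
Reagents that add atoms: none
Why: SN2 demethylation by thiolate at the O-methyl carbon cleaves the axial neopentyl-type ester without attack at its shielded carbonyl and without touching the alkenes or the free alcohol.

Step 16
Reactants: 24 7α-hydroxylabda-8(17),12E,14-trien-19-oic acid
Product: 26 7α-acetoxylabda-8(17),12E,14-trien-19-oic acid, via mixed anhydride 25 (not isolated)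
Conditions: Ac2O, pyridine, DMAP (cat.), 25 °C; then H2O/THF
Reagents that add atoms: acetic anhydride, CC(=O)OC(C)=O
Why: DMAP-catalysed acylation esterifies the axial allylic 7α-hydroxyl with retention, and the mixed anhydride formed at the C19 acid is hydrolysed back during the aqueous work-up.

Compound list
1 | (R)-(−)-carvone, (5R)-2-methyl-5-(prop-1-en-2-yl)cyclohex-2-en-1-one | O=C1C(C)=CC[C@@H](C(C)=C)C1 | starting material
2 | lithium dienolate of 1 (O–C1=C6, C2=C3) | [Li+].[O-]C1=C[C@H](C(C)=C)CC=C1C | intermediate
3 | (5R,6S)-2,6-dimethyl-5-(prop-1-en-2-yl)cyclohex-2-en-1-one (trans-6-methylcarvone, major epimer) | O=C1C(C)=CC[C@@H](C(C)=C)[C@@H]1C | intermediate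
4 | lithium dienolate of 3 (C6 trigonal) | [Li+].[O-]C1=C(C)[C@H](C(C)=C)CC=C1C | intermediate
5 | (5S,6R)-6-(hydroxymethyl)-2,6-dimethyl-5-(prop-1-en-2-yl)cyclohex-2-en-1-one (6-methyl cis, 6-CH2OH trans to isopropenyl) | O=C1C(C)=CC[C@@H](C(C)=C)[C@]1(C)CO | intermediate
6 | [(1S,6S)-1,3-dimethyl-2-methylidene-6-(prop-1-en-2-yl)cyclohex-3-en-1-yl]methanol | C=C1C(C)=CC[C@@H](C(C)=C)[C@]1(C)CO | intermediate
7 | bis-9-BBN adduct of 6 (O–B at the hydroxymethyl oxygen, C–B at the terminal carbon of the former isopropenyl group) | C=C1C(C)=CC[C@@H](C(C)CB2C3CCCC2CCC3)[C@]1(C)COB1C2CCCC1CCC2 | intermediate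
8 | 2-[6-(hydroxymethyl)-4,6-dimethyl-5-methylidenecyclohex-3-en-1-yl]propan-1-ol (ring centres as in 6, both epimers at the future C4) | C=C1C(C)=CC[C@@H](C(C)CO)[C@]1(C)CO | intermediate
9 | lactol of 10 (C19 hemiacetal carbon, O–C1H2 bridge) | C=C1C(C)=CC[C@H]2C(C)C(O)OC[C@]12C | intermediate
10 | trans-fused δ-lactone: ring B diene (9-methylidene, Δ7, 8-methyl, 5α-H, 10β-methyl) with C4H(CH3)–C19(=O)–O–C1H2 closing the lactone between C5 and C10 (C4 epimers) | C=C1C(C)=CC[C@H]2C(C)C(=O)OC[C@]12C | intermediate
11 | potassium 2-[6-(hydroxymethyl)-4,6-dimethyl-5-methylidenecyclohex-3-en-1-yl]propanoate | C=C1C(C)=CC[C@@H](C(C)C(=O)[O-])[C@]1(C)CO.[K+] | intermediate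
12 | methyl 2-[6-(hydroxymethyl)-4,6-dimethyl-5-methylidenecyclohex-3-en-1-yl]propanoate (10β-methyl, 10α-CH2OH, 5α-H) | C=C1C(C)=CC[C@@H](C(C)C(=O)OC)[C@]1(C)CO | intermediate
13 | methyl 2-(6-formyl-4,6-dimethyl-5-methylidenecyclohex-3-en-1-yl)propanoate (C1 aldehyde on C10, C19 ester on C4) | C=C1C(C)=CC[C@@H](C(C)C(=O)OC)[C@]1(C)C=O | intermediate
14 | lithium ester enolate of 13 (C4=C19) | C=C1C(C)=CC[C@@H](C(C)=C(OC)[O-])[C@]1(C)C=O.[Li+] | intermediate
15 | phosphorus ylide: methyl 2-(6-formyl-4,6-dimethyl-5-methylidenecyclohex-3-en-1-yl)-2-methyl-4-(triphenylphosphoranylidene)butanoate (C4 configured as in the target) | C=C1C(C)=CC[C@@H]([C@](C)(CC=P(c2ccccc2)(c2ccccc2)c2ccccc2)C(=O)OC)[C@]1(C)C=O | intermediate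
16 | methyl 12,13,14,15,16-pentanorlabda-1,7,9(11)-trien-19-oate (4α-methyl, 4β-CO2CH3, 5α-H, 10β-methyl) | C=C1C(C)=CC[C@@H]2[C@]1(C)C=CC[C@]2(C)C(=O)OC | intermediate
17 | B-(19-methoxy-19-oxo-12,13,14,15,16-pentanorlabda-1,7-dien-11-yl)-9-BBN (9α-H) | C1CCC2CCCC1B2C[C@H]1C(C)=CC[C@@H]2[C@]1(C)C=CC[C@]2(C)C(=O)OC | intermediate
18 | methyl 14,15,16-trinorlabda-1,7,12-trien-19-oate (9α-H, 9β-allyl) | C=CC[C@H]1C(C)=CC[C@@H]2[C@]1(C)C=CC[C@]2(C)C(=O)OC | intermediate
19 | methyl 14-oxo-15-norlabda-1,7,12E-trien-19-oate | O=C/C(C)=C/C[C@H]1C(C)=CC[C@@H]2[C@]1(C)C=CC[C@]2(C)C(=O)OC | intermediate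
20 | methyl 14-oxo-15-norlabda-7,12E-dien-19-oate | O=C/C(C)=C/C[C@H]1C(C)=CC[C@@H]2[C@]1(C)CCC[C@]2(C)C(=O)OC | intermediate
21 | methyl 7α,8α-epoxy-14-oxo-15-norlabd-12E-en-19-oate | O=C/C(C)=C/C[C@H]1[C@]2(C)O[C@@H]2C[C@@H]3[C@]1(C)CCC[C@]3(C)C(=O)OC | intermediate
22 | methyl 7α,8α-epoxylabda-12E,14-dien-19-oate | C=C/C(C)=C/C[C@H]1[C@]2(C)O[C@@H]2C[C@@H]3[C@]1(C)CCC[C@]3(C)C(=O)OC | intermediate
23 | methyl 7α-hydroxylabda-8(17),12E,14-trien-19-oate | C=C/C(C)=C/C[C@H]1C(=C)[C@H](O)C[C@@H]2[C@]1(C)CCC[C@]2(C)C(=O)OC | intermediate
24 | 7α-hydroxylabda-8(17),12E,14-trien-19-oic acid | C=C/C(C)=C/C[C@H]1C(=C)[C@H](O)C[C@@H]2[C@]1(C)CCC[C@]2(C)C(=O)O | intermediate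
25 | acetic 7α-acetoxylabda-8(17),12E,14-trien-19-oic anhydride | C=C/C(C)=C/C[C@H]1C(=C)[C@H](OC(C)=O)C[C@@H]2[C@]1(C)CCC[C@]2(C)C(=O)OC(C)=O | intermediate
26 | 7α-acetoxylabda-8(17),12E,14-trien-19-oic acid (CNP0135450.1) | C=C/C(C)=C/C[C@H]1C(=C)[C@H](OC(C)=O)C[C@@H]2[C@]1(C)CCC[C@]2(C)C(=O)O | target

Total step count: 16. Longest linear sequence: 16 steps (fully linear from (R)-carvone).

Steps most likely to fail

Step 8. What may go wrong: addition of the amide base or of the enolate to the aldehyde, slow Michael addition at the congested tetrasubstituted enolate carbon, or insufficient facial discrimination at C4. The fallback makes the two ring A bonds one at a time and sets out from lactone 10. LiN(iPr)2 in THF at −78 °C and allyl bromide alkylate the rigid trans-fused lactone enolate on the face opposite the axial C10 methyl group, giving the C4-allylated lactone F1 with C4 configured as in the target. KOH then MeI gives the hydroxy ester F2, Dess–Martin periodinane gives the aldehyde F3, and Ph3P=CH2 gives the vinyl compound F4. Ring-closing metathesis of the vinyl and allyl groups (second-generation Grubbs catalyst, CH2Cl2, 40 °C) closes C1=C2 with loss of ethene and comes back to the route at 16.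

Step 9. What may go wrong: failure of the palladium stage through slow transmetalation of the β-branched, hindered alkylborane, with protodeboronation or β-hydride loss taking over. The fallback sets out from 16. Hydroboration with 9-BBN as before, followed by oxidation (NaOH, H2O2), gives the primary alcohol F5 with C9 set in the same way. I2/PPh3/imidazole converts it into the iodide F6, and copper-catalysed substitution with CH2=CHMgBr (CuI, THF, −30 °C) forms C11–C12 and comes back to the route at 18.

Step 11. What may go wrong: loss of chemoselectivity through partial reduction of the conjugated enal alkene, or incomplete conversion at the hindered ring alkene. The fallback sets out from 19. Luche reduction (NaBH4, CeCl3, MeOH) gives the allylic alcohol F7. Homogeneous hydrogenation (H2, RhCl(PPh3)3, benzene), now free of an aldehyde that could be decarbonylated, saturates only the cis-disubstituted C1=C2 bond to give the alcohol F8. MnO2 oxidation of the allylic alcohol comes back to the route at 20.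

Further compounds
F1 | step 8 | C4-allylated trans-fused δ-lactone (allyl on the face opposite the C10 methyl group, C4 as in the target) | C=C1C(C)=CC[C@H]2[C@](C)(CC=C)C(=O)OC[C@]12C
F2 | step 8 | methyl 2-[6-(hydroxymethyl)-4,6-dimethyl-5-methylidenecyclohex-3-en-1-yl]-2-methylpent-4-enoate | C=C1C(C)=CC[C@@H]([C@](C)(CC=C)C(=O)OC)[C@]1(C)CO
F3 | step 8 | methyl 2-(6-formyl-4,6-dimethyl-5-methylidenecyclohex-3-en-1-yl)-2-methylpent-4-enoate | C=C1C(C)=CC[C@@H]([C@](C)(CC=C)C(=O)OC)[C@]1(C)C=O
F4 | step 8 | methyl 2-(6-ethenyl-4,6-dimethyl-5-methylidenecyclohex-3-en-1-yl)-2-methylpent-4-enoate | C=C1C(C)=CC[C@@H]([C@](C)(CC=C)C(=O)OC)[C@]1(C)C=C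
F5 | step 9 | methyl 11-hydroxy-12,13,14,15,16-pentanorlabda-1,7-dien-19-oate (9α-H) | OC[C@H]1C(C)=CC[C@@H]2[C@]1(C)C=CC[C@]2(C)C(=O)OC
F6 | step 9 | methyl 11-iodo-12,13,14,15,16-pentanorlabda-1,7-dien-19-oate (9α-H) | IC[C@H]1C(C)=CC[C@@H]2[C@]1(C)C=CC[C@]2(C)C(=O)OC
F7 | step 11 | methyl 14-hydroxy-15-norlabda-1,7,12E-trien-19-oate | OC/C(C)=C/C[C@H]1C(C)=CC[C@@H]2[C@]1(C)C=CC[C@]2(C)C(=O)OC
F8 | step 11 | methyl 14-hydroxy-15-norlabda-7,12E-dien-19-oate | OC/C(C)=C/C[C@H]1C(C)=CC[C@@H]2[C@]1(C)CCC[C@]2(C)C(=O)OC
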